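**Retrosynthetic overview**
Rings: A = methoxylated ring, B = para-phenylene, C = hydroxylated ring, D = meta-phenylene; all four are bought, and the 20-membered macrocycle (A–O–B–CH2CH2–C–O–D–CH2CH2–A) is the only ring made, and it is made last.
Pakyonol ⇐ macrocyclic ring C aldehyde (Baeyer–Villiger/Dakin: the ring C hydroxyl is carried as CHO).
Macrocyclic aldehyde ⇐ an acyclic three-ring styrenyl phenol (D–CH2CH2–A–O–B–vinyl) + 5-bromo-2-fluorobenzaldehyde in one pot: hydroboration/B-alkyl Suzuki builds the B–CH2CH2–C bridge, then SNAr of the ring D phenoxide at the C–F carbon forms the D–O–C ether and closes the macrocycle.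
Enabling feature: on ring C the ether carbon (C4) is ortho to the hydroxyl carbon (C3) and para to the bridge carbon (C1), so F/CHO/Br of one benzaldehyde map onto C4/C3/C1; CHO activates fluoride displacement and is the latent OH, Br takes the alkylborane.
Styrenyl phenol ⇐ 5-bromo-2-methoxyphenol + 4-fluorobenzaldehyde (SNAr, A–O–B), then 3-ethenylphenol (hydroboration/B-alkyl Suzuki, A–CH2CH2–D), then Wittig methylenation of the ring B aldehyde.

Key step: step 5

Remark: the target has no stereogenic centre and its SMILES carries no stereodescriptor, so no step has to set or preserve configuration. 9-BBN = 9-borabicyclo[3.3.1]nonane.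

Step 1
Reactants: 1 5-bromo-2-methoxyphenol; 2 4-fluorobenzaldehyde
Product: 3 4-(5-bromo-2-methoxyphenoxy)benzaldehyde
Conditions: K2CO3 (2 equiv), DMF, 130 °C
Reagents that add atoms: none
Why: Nucleophilic aromatic substitution (SNAr) of the para-formyl-activated fluoride by the guaiacol-type phenoxide, a pairing with close precedent for isovanillin-type phenols, while the unactivated C–Br bond and the aldehyde are inert to carbonate.

Step 2
Reactants: 4 3-hydroxybenzaldehyde
Product: 5 3-ethenylphenol
Conditions: Ph3PCH3Br (2.3 equiv), KOtBu (2.3 equiv), THF, 0 °C to rt; aq NH4Cl; used freshly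
Reagents that add atoms: methyltriphenylphosphonium bromide, C[P+](c1ccccc1)(c1ccccc1)c1ccccc1.[Br-]
Why: Wittig methylenation with excess ylide, the first equivalent of base only forming the phenoxide, which does not hinder olefination of the meta-formyl group.

Step 3
Reactants: 5 3-ethenylphenol; 3 4-(5-bromo-2-methoxyphenoxy)benzaldehyde
Product: 7 4-[5-[2-(3-hydroxyphenyl)ethyl]-2-methoxyphenoxy]benzaldehyde, via bis-9-BBN adduct 6 (not isolated)
Conditions: 5 (1.2 equiv), 9-BBN (2.5 equiv), THF, 0 °C to rt; H2O (quench of residual B–H); then 3, Pd(OAc)2 (3 mol %), SPhos (6 mol %), aq K3PO4 (3 equiv), THF, 60 °C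
Reagents that add atoms: none
Why: 9-BBN hydroborates the styrene with anti-Markovnikov selectivity (one further equivalent being taken up by the phenol O–H as a borinate that the aqueous base cleaves again) and the primary alkylborane then undergoes B-alkyl Suzuki–Miyaura coupling at the only C–Br bond of 3, the electron-rich ligand SPhos speeding oxidative addition into the anisole-type bromide and reductive elimination ahead of β-hydride loss, while the aryl aldehyde should not be attacked by the borate once free B–H is quenched.

Step 4
Reactants: 7 4-[5-[2-(3-hydroxyphenyl)ethyl]-2-methoxyphenoxy]benzaldehyde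
Product: 8 3-[2-[3-(4-ethenylphenoxy)-4-methoxyphenyl]ethyl]phenol
Conditions: Ph3PCH3Br (3 equiv), KOtBu (3 equiv), THF, 0 °C to rt; aq NH4Cl
Reagents that add atoms: methyltriphenylphosphonium bromide, C[P+](c1ccccc1)(c1ccccc1)c1ccccc1.[Br-]
Why: Wittig methylenation of the ring B aldehyde with excess ylide in the presence of the phenoxide gives the styrene that serves as the two-carbon bridge precursor.

Step 5
Reactants: 8 3-[2-[3-(4-ethenylphenoxy)-4-methoxyphenyl]ethyl]phenol; 9 5-bromo-2-fluorobenzaldehyde
Product: 12 ring C formyl macrocycle (pakyonol with CHO in place of OH), via bis-9-BBN adduct 10 (not isolated), via seco fluoroaldehyde 11 (not isolated)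
Conditions: 9-BBN (2.3 equiv), THF, rt; H2O (quench of residual B–H); then 9 (1.05 equiv), Pd(OAc)2 (5 mol %), SPhos (10 mol %), aq K3PO4 (3 equiv), THF, 50 °C; then syringe-pump addition of the crude mixture to Cs2CO3 (4 equiv), DMF, 110 °C (final 2 mM)
Reagents that add atoms: none
Why: 9-BBN adds anti-Markovnikov to the styrene of 8 (its second equivalent is consumed by the phenol O–H as a borinate that the base later hydrolyses) to give the primary alkylborane 10, which after oxidative addition of Pd(0) into the C–Br bond of 9, base-assisted transmetalation and reductive elimination forms the ring B–CH2CH2–ring C bond of 11 (B-alkyl Suzuki–Miyaura coupling). On transfer into hot Cs2CO3/DMF the ring D phenoxide adds to the C–F carbon of ring C ortho to the formyl group and fluoride leaves from the Meisenheimer intermediate, the closest known reaction type being the intramolecular SNAr diaryl-ether macrocyclisation of fluoroarenes bearing an ortho acceptor. The only ring closed is the 20-membered macrocycle, formed by intramolecular O-arylation at an sp2 carbon under high dilution. No stereocentre is created. The step needs chemoselectivity among the three functions of 9 and a fixed order of events: Pd engages only the C–Br bond, the alkylborate should not reduce or add to the aryl aldehyde at 50 °C once residual B–H is quenched, and fluoride displacement should be slow in wet THF with phosphate and be switched on only by Cs2CO3 in DMF at 110 °C, so that the bimolecular C–C coupling precedes the unimolecular C–O closure. Regiochemistry is fixed by 9 itself: Br para to F places the ethano bridge para to the new ether oxygen, and CHO ortho to F marks the future hydroxyl carbon.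

Step 6
Reactants: 12 ring C formyl macrocycle
Product: 14 pakyonol, via aryl formate 13 (not isolated)
Conditions: mCPBA (1.5 equiv), CH2Cl2, 0 °C to rt; then K2CO3 (cat.), MeOH, rt
Reagents that add atoms: 3-chloroperbenzoic acid, OOC(=O)c1cccc(Cl)c1
Why: Baeyer–Villiger oxidation with a Dakin-type outcome: in the Criegee adduct the electron-rich ring C carbon flanked by the ortho-aryloxy group migrates to oxygen to give the aryl formate, which mild methanolysis cleaves to the phenol, and no alkene, amine or other peracid-sensitive group is left in 12.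

**Compound list**
1 | 5-bromo-2-methoxyphenol | COc1ccc(Br)cc1O | starting material
2 | 4-fluorobenzaldehyde | O=Cc1ccc(F)cc1 | starting material
3 | 4-(5-bromo-2-methoxyphenoxy)benzaldehyde | COc1ccc(Br)cc1Oc1ccc(C=O)cc1 | intermediate
4 | 3-hydroxybenzaldehyde | O=Cc1cccc(O)c1 | starting material
5 | 3-ethenylphenol | C=Cc1cccc(O)c1 | intermediate
6 | 9-[2-[3-(9-borabicyclo[3.3.1]nonan-9-yloxy)phenyl]ethyl]-9-borabicyclo[3.3.1]nonane (bis-9-BBN adduct of 5) | c1cc(CCB2C3CCCC2CCC3)cc(OB2C3CCCC2CCC3)c1 | intermediate
7 | 4-[5-[2-(3-hydroxyphenyl)ethyl]-2-methoxyphenoxy]benzaldehyde | COc1ccc(CCc2cccc(O)c2)cc1Oc1ccc(C=O)cc1 | intermediate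
8 | 3-[2-[3-(4-ethenylphenoxy)-4-methoxyphenyl]ethyl]phenol | COc1ccc(CCc2cccc(O)c2)cc1Oc1ccc(C=C)cc1 | intermediate
9 | 5-bromo-2-fluorobenzaldehyde | O=Cc1cc(Br)ccc1F | starting material
10 | bis-9-BBN adduct of 8 (B-alkyl-9-BBN at the former vinyl terminus, 9-BBN borinate on the ring D oxygen) | COc1ccc(CCc2cccc(OB3C4CCCC3CCC4)c2)cc1Oc1ccc(CCB2C3CCCC2CCC3)cc1 | intermediate
11 | 2-fluoro-5-[2-[4-[5-[2-(3-hydroxyphenyl)ethyl]-2-methoxyphenoxy]phenyl]ethyl]benzaldehyde | COc1ccc(CCc2cccc(O)c2)cc1Oc1ccc(CCc2ccc(F)c(C=O)c2)cc1 | intermediate
12 | ring C formyl macrocycle: pakyonol skeleton with CHO in place of the hydroxyl (CHO ortho to the C–O–D ether oxygen, meta to the ethano bridge) | COc1ccc2cc1Oc1ccc(cc1)CCc1ccc(c(C=O)c1)Oc1cccc(c1)CC2 | intermediate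
13 | formate ester of pakyonol (ring C O–CHO) | COc1ccc2cc1Oc1ccc(cc1)CCc1ccc(c(OC=O)c1)Oc1cccc(c1)CC2 | intermediate
14 | pakyonol | COc1ccc2cc1Oc1ccc(cc1)CCc1ccc(c(O)c1)Oc1cccc(c1)CC2 | target

**Step count and risks**
Total step count: 6. Longest linear sequence: 5 steps (steps 1, 3, 4, 5, 6); step 2 is a one-step branch.

Steps most likely to fail:

Step 5. The formyl group of 9 may be reduced by residual B–H or by hydride transfer from the alkylborane, fluoride displacement may begin before the C–C coupling is complete, and chain growth may compete with ring closure. The fallback separates the three events and masks the formyl group during the boron chemistry. It sets out from 8 and 9: 9 is converted with ethylene glycol and TsOH (toluene, Dean–Stark) into 2-(5-bromo-2-fluorophenyl)-1,3-dioxolane F1, whose acetal does not activate the fluoride. 8 is hydroborated as before (adduct 10) and coupled with F1 (Pd(OAc)2, SPhos, aq K3PO4, THF, 50 °C) to give the seco acetal F2. 1 M HCl in THF releases the seco fluoroaldehyde 11, which is now isolated and purified and then cyclised in a separate operation by slow addition to Cs2CO3 in DMF at 110 °C. The route is rejoined at 12.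

Step 3. Oxidative addition into the electron-rich C–Br bond may be slow, which would let protodeboronation or β-hydride loss from the phenethylborane and slow hydride transfer to the aldehyde take over. The fallback avoids boron altogether. It sets out from 3 and 5: a Mizoroki–Heck reaction (Pd(OAc)2, P(o-tol)3, Et3N, DMF, 110 °C) should give the (E)-stilbene aldehyde F3, and hydrogenation of the C=C bond over a sulfide-poisoned catalyst that spares aryl aldehydes (H2, Pd/C, Ph2S, EtOAc, rt) should give 7, where the route is rejoined.

Step 6. Hydride instead of aryl migration in the Criegee adduct would give the carboxylic acid, and the peracid may further oxidise the electron-rich phenolic product. The fallback uses a nitro group as activator and latent hydroxyl, so no peracid is needed. It sets out from 8: SNAr with commercial 4-bromo-1-fluoro-2-nitrobenzene (K2CO3, DMF, rt) should give the bromo nitro diaryl ether styrene F4. Hydroboration (9-BBN, THF, rt; the nitro group is inert) gives the alkylborane F5 in the flask, and intramolecular B-alkyl Suzuki–Miyaura macrocyclisation (PdCl2(dppf), aq K3PO4, THF/DMF, 60 °C, slow addition, 2 mM) closes the ring to the macrocyclic nitroarene F6. Fe/NH4Cl (EtOH/H2O, 80 °C) gives the macrocyclic aniline F7. Diazotisation (NaNO2, aq H2SO4, 0 °C) gives the diazonium hydrogensulfate F8, which is hydrolysed with Cu(NO3)2/Cu2O in water at rt to 14, the target.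

**Further compounds**
F1 | step 5 | 2-(5-bromo-2-fluorophenyl)-1,3-dioxolane | Fc1ccc(Br)cc1C1OCCO1
F2 | step 5 | 3-[2-[3-[4-[2-[3-(1,3-dioxolan-2-yl)-4-fluorophenyl]ethyl]phenoxy]-4-methoxyphenyl]ethyl]phenol (seco acetal) | COc1ccc(CCc2cccc(O)c2)cc1Oc1ccc(CCc2ccc(F)c(C3OCCO3)c2)cc1
F3 | step 3 | 4-[5-[(E)-2-(3-hydroxyphenyl)ethenyl]-2-methoxyphenoxy]benzaldehyde | COc1ccc(/C=C/c2cccc(O)c2)cc1Oc1ccc(C=O)cc1
F4 | step 6 | 4-bromo-1-[3-[2-[3-(4-ethenylphenoxy)-4-methoxyphenyl]ethyl]phenoxy]-2-nitrobenzene | COc1ccc(CCc2cccc(Oc3ccc(Br)cc3[N+](=O)[O-])c2)cc1Oc1ccc(C=C)cc1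
F5 | step 6 | B-alkyl-9-BBN adduct of F4 (boron at the former vinyl terminus) | COc1ccc(CCc2cccc(Oc3ccc(Br)cc3[N+](=O)[O-])c2)cc1Oc1ccc(CCB2C3CCCC2CCC3)cc1
F6 | step 6 | macrocyclic nitroarene (pakyonol with NO2 in place of OH) | COc1ccc2cc1Oc1ccc(cc1)CCc1ccc(c([N+](=O)[O-])c1)Oc1cccc(c1)CC2
F7 | step 6 | macrocyclic aniline (pakyonol with NH2 in place of OH) | COc1ccc2cc1Oc1ccc(cc1)CCc1ccc(c(N)c1)Oc1cccc(c1)CC2
F8 | step 6 | macrocyclic arenediazonium hydrogensulfate (N2+ in place of OH) | COc1ccc2cc1Oc1ccc(cc1)CCc1ccc(c([N+]#N)c1)Oc1cccc(c1)CC2.OS(=O)(=O)[O-]
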